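**Strategy.** The lactone ring is disconnected at the bond between the benzylic carbon C3 and the ring oxygen O2, together with the C1'–C2' bond of the side chain. One radical oxyalkylation, catalysed by Cu(MeCN)4PF6 and a chiral bisoxazoline, forms both bonds. A 12-oxotridecyl radical, released from an alkanoyl 3-chlorobenzoyl peroxide, adds to the vinyl terminus of 2-ethenyl-4,6-dimethoxybenzoic acid. The benzylic radical so formed is captured enantioselectively by the copper-bound ortho carboxylate, closing the five-membered lactone and setting C3. The step exploits that C3 is benzylic, on C3a of the benzene ring, next to C7a that carries the carboxyl carbon C1. Both precursors are achiral and two steps from commercial materials.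

Key step: step 5

Assumption: one enantiomer of the tert-butyl bisoxazoline, not assigned in advance, is taken to deliver the (S)-lactone; the sense of induction would be checked on first use, both enantiomers of the ligand being equally available.

**Step 1**
Reactants: 1 2-bromo-3,5-dimethoxybenzaldehyde
Product: 2 2-bromo-1-ethenyl-3,5-dimethoxybenzene
Conditions: Ph3PCH3Br, KOtBu, THF, 0 °C to rt
Reagents that add atoms: methyltriphenylphosphonium bromide, C[P+](c1ccccc1)(c1ccccc1)c1ccccc1.[Br-]
Why: Wittig olefination of the aryl aldehyde with the non-stabilised ylide made in the flask should give the styrene, the aryl bromide and the methyl ethers being inert to the ylide.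

**Step 2**
Reactants: 2 2-bromo-1-ethenyl-3,5-dimethoxybenzene
Product: 4 2-ethenyl-4,6-dimethoxybenzoic acid, via aryllithium 3 (not isolated)
Conditions: n-BuLi, THF, −78 °C; then CO2 (gas), −78 °C to rt; aq. HCl
Reagents that add atoms: carbon dioxide, O=C=O
Why: Bromine–lithium exchange at −78 °C is much faster than addition of butyllithium to the styrene, the aryllithium 3 is stabilised by the flanking methoxy group, and carboxylation followed by acidification should give the benzoic acid.

**Step 3**
Reactants: 5 methyl 11-bromoundecanoate; 6 ethyl acetoacetate
Product: 9 13-oxotetradecanoic acid, via alkylated keto diester 7 (not isolated), via 2-acetyltridecanedioic acid 8 (not isolated)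
Conditions: 6 (1.5 equiv), NaH, THF/DMF, 0 °C; then 5, NaI (cat.), 60 °C; then aq. NaOH, MeOH, 50 °C; then HCl to pH 1, 80 °C
Reagents that add atoms: sodium hydroxide, [Na+].[OH-]
Why: Acetoacetic ester synthesis, in which C-alkylation of the sodium enolate of 6 by the primary bromide, saponification of both esters and decarboxylation of the β-keto acid 8 on acidification should give the methyl ketone acid.

**Step 4**
Reactants: 9 13-oxotetradecanoic acid
Product: 10 3-chlorobenzoyl 13-oxotetradecanoyl peroxide
Conditions: mCPBA (dried, freed of 3-chlorobenzoic acid, 1.05 equiv), DCC (1.1 equiv), CH2Cl2, 0 °C, dark; cold filtration, short silica plug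
Reagents that add atoms: mCPBA (3-chloroperoxybenzoic acid), O=C(OO)c1cccc(Cl)c1
Why: Carbodiimide-mediated acylation of a peracid, in which DCC activates 9 as its O-acylisourea and the peroxy hydroxyl of mCPBA attacks it to give the unsymmetrical diacyl peroxide from one molecule of acid and one of peracid, a standard preparation of alkanoyl aroyl peroxides, and at 0 °C without strong acid the coupling should outrun Baeyer–Villiger oxidation of the unstrained methyl ketone.

**Step 5**
Reactants: 4 2-ethenyl-4,6-dimethoxybenzoic acid; 10 3-chlorobenzoyl 13-oxotetradecanoyl peroxide
Product: 13 (3S)-5,7-dimethoxy-3-(13-oxotetradecyl)-2-benzofuran-1(3H)-one (CJ-13,108), via 12-oxotridecyl radical 11 (not isolated), via benzylic radical 12 (not isolated)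
Conditions: Cu(MeCN)4PF6 (10 mol%), 2,2'-(propane-2,2-diyl)bis(4-tert-butyl-4,5-dihydro-1,3-oxazole) (12 mol%; the enantiomer that gives the (S)-lactone), 10 (1.5 equiv), EtOAc, rt, argon
Reagents that add atoms: none
Why: Monovalent copper cleaves the O–O bond of 10 by single-electron transfer, the electron-poor aroyl half leaving as a divalent copper 3-chlorobenzoate and the alkanoyloxyl half losing CO2 at once to give the primary radical 11, which adds to the unsubstituted vinyl terminus of 4 to give the benzylic radical 12; the bisoxazoline-bound divalent copper, which takes up the ortho carboxylate of the substrate by exchange with 3-chlorobenzoate, captures 12 and forms the benzylic C–O bond by reductive elimination from trivalent copper, returning monovalent copper. The closest known reaction type is the enantioselective radical oxyalkylation (carbolactonisation) of 2-alkenylbenzoic and pent-4-enoic acids with diacyl peroxides under monovalent copper/bisoxazoline catalysis, supported by the enantioselective capture of secondary benzylic radicals from styrenes by the same catalyst family. The five-membered lactone closes by attack of the carboxylate oxygen on the benzylic carbon, a 5-exo closure with respect to the original alkene that passes through a six-membered chelate in which copper holds both the carboxylate and the benzylic carbon. C3 is the only stereocentre and is set under catalyst control, the C2-symmetric tert-butyl bisoxazoline having to distinguish the two faces of the planar radical (H against the long CH2R chain) in the C–O bond-forming event. The step needs regioselective radical addition, secured by benzylic stabilisation and the unhindered CH2 terminus, and intramolecular C–O formation in preference to ester formation with the released 3-chlorobenzoate or to oligomerisation, secured by chelation of the ortho carboxylate to the copper that traps the radical. The methyl ketone, the aryl ethers and the product lactone should be inert to these neutral conditions.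

**Compound list**
1 | 2-bromo-3,5-dimethoxybenzaldehyde | O=Cc1cc(OC)cc(OC)c1Br | starting material
2 | 2-bromo-1-ethenyl-3,5-dimethoxybenzene | C=Cc1cc(OC)cc(OC)c1Br | intermediate
3 | (2-ethenyl-4,6-dimethoxyphenyl)lithium | [Li]c1c(C=C)cc(OC)cc1OC | intermediate (not isolated)
4 | 2-ethenyl-4,6-dimethoxybenzoic acid | C=Cc1cc(OC)cc(OC)c1C(=O)O | intermediate
5 | methyl 11-bromoundecanoate | COC(=O)CCCCCCCCCCBr | starting material
6 | ethyl acetoacetate (ethyl 3-oxobutanoate) | CCOC(=O)CC(C)=O | starting material
7 | methyl 12-(ethoxycarbonyl)-13-oxotetradecanoate | CCOC(=O)C(CCCCCCCCCCC(=O)OC)C(C)=O | intermediate (not isolated)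
8 | 2-acetyltridecanedioic acid | CC(=O)C(CCCCCCCCCCC(=O)O)C(=O)O | intermediate (not isolated)
9 | 13-oxotetradecanoic acid | CC(=O)CCCCCCCCCCCC(=O)O | intermediate
10 | 3-chlorobenzoyl 13-oxotetradecanoyl peroxide | CC(=O)CCCCCCCCCCCC(=O)OOC(=O)c1cccc(Cl)c1 | intermediate
11 | 12-oxotridecyl radical | [CH2]CCCCCCCCCCC(C)=O | intermediate (not isolated)
12 | 1-(2-carboxy-3,5-dimethoxyphenyl)-14-oxopentadecyl radical | COc1cc(OC)c(C(=O)O)c([CH]CCCCCCCCCCCCC(C)=O)c1 | intermediate (not isolated)
13 | (3S)-5,7-dimethoxy-3-(13-oxotetradecyl)-2-benzofuran-1(3H)-one (CJ-13,108) | COc1cc(OC)c2c(c1)[C@H](CCCCCCCCCCCCC(C)=O)OC2=O | target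

**Total step count:** 5
**Longest linear sequence:** 3 steps (1, 2, 5 or 3, 4, 5)

**Steps most likely to fail**

Step 5. The C–O bond-forming event may show poor facial discrimination, because the benzylic radical is secondary and the ligand must tell H from a flexible chain; radical oligomerisation of the styrene may also compete. The fallback moves stereocontrol from the catalyst to a physical resolution. It sets out from 4 and 10, which would be joined without asymmetric induction (Cu(MeCN)4PF6, 1,10-phenanthroline, EtOAc, rt) to give racemic 5,7-dimethoxy-3-(13-oxotetradecyl)-2-benzofuran-1(3H)-one F1. The enantiomers would then be separated by preparative chromatography on a cellulose tris(3,5-dimethylphenylcarbamate) phase (supercritical CO2/MeOH). The (3R)-5,7-dimethoxy-3-(13-oxotetradecyl)-2-benzofuran-1(3H)-one F2 is set aside, and the (S)-enantiomer is 13, where the fallback returns to the route.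

Step 4. The peracid may oxidise the methyl ketone in a Baeyer–Villiger sense during the coupling, or the peroxide may decompose by homolysis or carboxy inversion during isolation. The fallback changes the radical precursor and its mode of activation. It sets out from 9, which would be esterified (N-hydroxyphthalimide, N,N'-diisopropylcarbodiimide, DMAP cat., CH2Cl2, rt) to the redox-active ester 1,3-dioxoisoindolin-2-yl 13-oxotetradecanoate F3. Photoreductive decarboxylation of this ester releases the same radical 11. It would be united with 4 under dual photoredox/copper catalysis (fac-Ir(ppy)3, Cu(MeCN)4PF6, the tert-butyl bisoxazoline of the enantiomeric series that gives the (S)-lactone, blue LEDs, EtOAc, rt), a known manifold for enantioselective capture of benzylic radicals, returning to the route at 13.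

Step 2. Butyllithium or the aryllithium may add across the styrene (carbolithiation and anionic oligomerisation) in competition with halogen–lithium exchange. The fallback replaces the organolithium by a palladium-catalysed carbonylation. It sets out from 2, which would be methoxycarbonylated (Pd(OAc)2, Xantphos, CO 1 atm, MeOH, Et3N, toluene, 90 °C) to methyl 2-ethenyl-4,6-dimethoxybenzoate F4. The hindered ester would then be saponified (KOH, EtOH/H2O, reflux; then HCl), returning to the route at 4.

**Further compounds**
F1 | step 5 | rac-5,7-dimethoxy-3-(13-oxotetradecyl)-2-benzofuran-1(3H)-one | COc1cc(OC)c2c(c1)C(CCCCCCCCCCCCC(C)=O)OC2=O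
F2 | step 5 | (3R)-5,7-dimethoxy-3-(13-oxotetradecyl)-2-benzofuran-1(3H)-one | COc1cc(OC)c2c(c1)[C@@H](CCCCCCCCCCCCC(C)=O)OC2=O
F3 | step 4 | 1,3-dioxoisoindolin-2-yl 13-oxotetradecanoate | CC(=O)CCCCCCCCCCCC(=O)ON1C(=O)c2ccccc2C1=O
F4 | step 2 | methyl 2-ethenyl-4,6-dimethoxybenzoate | C=Cc1cc(OC)cc(OC)c1C(=O)OC
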